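**Plan**

- Retrosynthesis cuts first the benzylic C1''–C2'' bond together with the C3''–CH3 bond (chalcone benzylic bromide + terminal alkyne + Me3Al), then the chalcone Cα=Cβ bond (Claisen–Schmidt), then the C6''–C7'' bond (isopropenyl Grignard on a Weinreb amide).
- Enabling feature: C2''=C3'' is an E-trisubstituted olefin whose C3''-methyl is cis to C1'', which is exactly what syn-methylmetalation of a terminal alkyne delivers. C1'' sits on C3' of the carbonyl-bearing ring between the C2' and C4' oxygens, so it can be carried from the start as a C3'-methyl group and turned into CH2Br.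
- Forward: methyl ketone 1 + aldehyde 2 → chalcone → triacetate → benzylic bromide; separately pent-4-ynoic acid → isopropenyl ynone → (R)-alcohol → TBS ether. The two halves are joined last but one by one-pot methylalumination/Pd benzylation, and deprotection ends the route.
- Stereochemistry: C6'' (R) from a CBS reduction; C2''=C3'' (E) from the syn-carbometalation and a stereoretentive coupling; the chalcone olefin (E) is the thermodynamic isomer.
- Helpers: three aryl acetates (mask the phenols, deactivate the rings for the radical bromination, make chroman formation impossible during desilylation) and one TBS ether, all removed in the last step.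

Key step: step 8

Remark: primed locants refer to the ring that bears the carbonyl (C1' carries C=O), double-primed locants to the C10 side chain (C1'' benzylic to C8''); compounds 1, 2 and 6 are taken as commercial.

**Route**

Step 1
Reactants: 1 1-(2,4-dihydroxy-3-methylphenyl)ethan-1-one; 2 4-hydroxybenzaldehyde
Product: 3 (2E)-1-(2,4-dihydroxy-3-methylphenyl)-3-(4-hydroxyphenyl)prop-2-en-1-one
Conditions: BF3·OEt2, 1,4-dioxane, rt; aq. work-up
Reagents that add atoms: none
Why: Lewis-acid-mediated Claisen–Schmidt (aldol) condensation, in which the 2'-hydroxy ketone enolises as its difluoroboron chelate and dehydration should give the thermodynamically favoured E-enone without phenol protection; no acid-sensitive group is present yet.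

Step 2
Reactants: 3 (2E)-1-(2,4-dihydroxy-3-methylphenyl)-3-(4-hydroxyphenyl)prop-2-en-1-one
Product: 4 (2E)-1-[2,4-bis(acetyloxy)-3-methylphenyl]-3-[4-(acetyloxy)phenyl]prop-2-en-1-one
Conditions: Ac2O, pyridine, DMAP (cat.), CH2Cl2, 0 °C → rt
Reagents that add atoms: acetic anhydride, CC(=O)OC(C)=O
Why: DMAP-catalysed O-acetylation should cap all three phenols (the chelated 2'-OH included), removing acidic protons and deactivating both rings toward electrophilic bromination.

Step 3
Reactants: 4 (2E)-1-[2,4-bis(acetyloxy)-3-methylphenyl]-3-[4-(acetyloxy)phenyl]prop-2-en-1-one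
Product: 5 (2E)-1-[2,4-bis(acetyloxy)-3-(bromomethyl)phenyl]-3-[4-(acetyloxy)phenyl]prop-2-en-1-one
Conditions: NBS (1.05 equiv), AIBN (cat.), PhCF3, 85 °C, dark
Reagents that add atoms: N-bromosuccinimide, O=C1CCC(=O)N1Br
Why: Wohl–Ziegler radical bromination, for which the C3'-methyl offers the only benzylic C–H bonds, while the acetoxy groups suppress ring bromination and the low stationary Br2 concentration should spare the electron-poor enone C=C.

Step 4
Reactants: 6 pent-4-ynoic acid
Product: 8 N-methoxy-N-methylpent-4-ynamide, via pent-4-ynoyl imidazolide 7 (not isolated)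
Conditions: CDI (1.1 equiv), CH2Cl2, rt; then MeNH(OMe)·HCl (1.2 equiv), rt
Reagents that add atoms: 1,1'-carbonyldiimidazole, O=C(n1ccnc1)n1ccnc1 (its atoms stay only in 7); N,O-dimethylhydroxylamine hydrochloride, CNOC.Cl
Why: CDI activation to the acyl imidazolide followed by aminolysis is a standard Weinreb amide synthesis and leaves the terminal alkyne untouched.

Step 5
Reactants: 8 N-methoxy-N-methylpent-4-ynamide
Product: 9 2-methylhept-1-en-6-yn-3-one
Conditions: isopropenylmagnesium bromide (2.2 equiv), THF, −20 → 0 °C; inverse quench into cold 1 M HCl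
Reagents that add atoms: isopropenylmagnesium bromide, C=C(C)[Mg]Br
Why: Weinreb ketone synthesis, in which the five-membered magnesium chelate stops the addition at the ketone stage; the extra equivalent covers partial deprotonation of the alkyne C–H and the cold acidic quench should prevent aza-Michael addition of the released amine to the enone.

Step 6
Reactants: 9 2-methylhept-1-en-6-yn-3-one
Product: 10 (3R)-2-methylhept-1-en-6-yn-3-ol
Conditions: (S)-Me-CBS (0.2 equiv), catecholborane (1.5 equiv), toluene, −78 °C; then MeOH, aq. NaOH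
Reagents that add atoms: none
Why: Corey–Bakshi–Shibata reduction, in which the α-branched isopropenyl group acts as the large and the CH2CH2 chain as the small substituent, so the (S)-oxazaborolidine should deliver hydride to the face that gives the (R)-carbinol; catecholborane at −78 °C does not hydroborate the alkyne or the alkene.

Step 7
Reactants: 10 (3R)-2-methylhept-1-en-6-yn-3-ol
Product: 11 tert-butyldimethyl{[(3R)-2-methylhept-1-en-6-yn-3-yl]oxy}silane
Conditions: TBSCl, imidazole, DMF, rt
Reagents that add atoms: tert-butyldimethylsilyl chloride, CC(C)(C)[Si](C)(C)Cl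
Why: standard silylation of a secondary alcohol; the TBS ether tolerates Me3Al and can later be removed with fluoride, and the stereocentre is not touched.

Step 8
Reactants: 11 tert-butyldimethyl{[(3R)-2-methylhept-1-en-6-yn-3-yl]oxy}silane; 5 (2E)-1-[2,4-bis(acetyloxy)-3-(bromomethyl)phenyl]-3-[4-(acetyloxy)phenyl]prop-2-en-1-one
Product: 13 (2E)-1-{2,4-bis(acetyloxy)-3-[(2E,6R)-6-(tert-butyldimethylsilyloxy)-3,7-dimethylocta-2,7-dien-1-yl]phenyl}-3-[4-(acetyloxy)phenyl]prop-2-en-1-one, via alkenylalane 12 (not isolated)
Conditions: 11 (1.3 equiv), Me3Al (2.0 equiv), Cp2ZrCl2 (0.25 equiv), CH2Cl2, 0 °C → rt; volatiles incl. excess Me3Al removed in vacuo; THF; then 5 (1.0 equiv), Pd(PPh3)4 (5 mol %), 0 °C → rt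
Reagents that add atoms: trimethylaluminium, C[Al](C)C
Why: Zirconocene-catalysed syn-methylalumination of the terminal alkyne (Negishi carboalumination) puts CH3 on the internal carbon and AlMe2 on the terminal carbon on the same side, so the C3''-methyl and the E geometry of C2''=C3'' are fixed together; Pd(0) then inserts into the benzylic C–Br bond of 5, the alkenyl group passes from Al to Pd with retention and reductive elimination forms the C1''–C2'' bond. The closest known reaction type is the one-pot carboalumination/Pd- or Ni-catalysed coupling of alkenylalanes with benzylic halides, established for allylated arenes and for chloromethylated quinones whose carbonyl groups are far more electrophilic than those of 5. No ring is closed and no stereocentre is created; C6'' is remote from the reacting centres and its silyl ether is inert. The step needs regioselective carbometalation (secured by the terminal alkyne and by the inertness of the 1,1-disubstituted C7''=C8'' olefin toward the achiral zirconocene), retention of olefin geometry (inherent in transmetalation and reductive elimination), and chemoselection of the benzylic bromide over the enone and the three aryl acetates (secured by stripping the excess Me3Al, by THF coordination of the alane, which suppresses uncatalysed carbonyl addition, and by the fast oxidative addition of Pd(0) to a benzylic bromide). The position of the chain on the ring is not at issue because C1'' was on C3' from the start.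

Step 9
Reactants: 13 (2E)-1-{2,4-bis(acetyloxy)-3-[(2E,6R)-6-(tert-butyldimethylsilyloxy)-3,7-dimethylocta-2,7-dien-1-yl]phenyl}-3-[4-(acetyloxy)phenyl]prop-2-en-1-one
Product: 15 (2E)-1-{2,4-dihydroxy-3-[(2E,6R)-6-hydroxy-3,7-dimethylocta-2,7-dien-1-yl]phenyl}-3-(4-hydroxyphenyl)prop-2-en-1-one, via desilylated triacetate 14 (not isolated)
Conditions: HF·pyridine, pyridine, THF, 0 °C → rt; then MeOH, K2CO3 (excess), 0 °C → rt; aq. NH4Cl
Reagents that add atoms: none
Why: fluoride cleavage of the Si–O bond is run while the phenols are still acetylated, so acid-induced chroman formation onto C3'' cannot occur, and the following carbonate-mediated transesterification (Zemplén-type) should free the three phenols under mild base that neither isomerises the olefins nor closes the 2'-hydroxychalcone to a flavanone.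

**Compound list**

1 | 1-(2,4-dihydroxy-3-methylphenyl)ethan-1-one | CC(=O)c1ccc(O)c(C)c1O | starting material
2 | 4-hydroxybenzaldehyde | O=Cc1ccc(O)cc1 | starting material
3 | (2E)-1-(2,4-dihydroxy-3-methylphenyl)-3-(4-hydroxyphenyl)prop-2-en-1-one | Cc1c(O)ccc(C(=O)/C=C/c2ccc(O)cc2)c1O | intermediate
4 | (2E)-1-[2,4-bis(acetyloxy)-3-methylphenyl]-3-[4-(acetyloxy)phenyl]prop-2-en-1-one | Cc1c(OC(C)=O)ccc(C(=O)/C=C/c2ccc(OC(C)=O)cc2)c1OC(C)=O | intermediate
5 | (2E)-1-[2,4-bis(acetyloxy)-3-(bromomethyl)phenyl]-3-[4-(acetyloxy)phenyl]prop-2-en-1-one | BrCc1c(OC(C)=O)ccc(C(=O)/C=C/c2ccc(OC(C)=O)cc2)c1OC(C)=O | intermediate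
6 | pent-4-ynoic acid | C#CCCC(=O)O | starting material
7 | 1-(1H-imidazol-1-yl)pent-4-yn-1-one | C#CCCC(=O)n1ccnc1 | intermediate
8 | N-methoxy-N-methylpent-4-ynamide | C#CCCC(=O)N(C)OC | intermediate
9 | 2-methylhept-1-en-6-yn-3-one | C=C(C)C(=O)CCC#C | intermediate
10 | (3R)-2-methylhept-1-en-6-yn-3-ol | C=C(C)[C@H](O)CCC#C | intermediate
11 | tert-butyldimethyl{[(3R)-2-methylhept-1-en-6-yn-3-yl]oxy}silane | C=C(C)[C@H](O[Si](C)(C)C(C)(C)C)CCC#C | intermediate
12 | [(1E,5R)-5-(tert-butyldimethylsilyloxy)-2,6-dimethylhepta-1,6-dien-1-yl]dimethylalumane | C=C(C)[C@H](O[Si](C)(C)C(C)(C)C)CC/C(C)=C/[Al](C)C | intermediate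
13 | (2E)-1-{2,4-bis(acetyloxy)-3-[(2E,6R)-6-(tert-butyldimethylsilyloxy)-3,7-dimethylocta-2,7-dien-1-yl]phenyl}-3-[4-(acetyloxy)phenyl]prop-2-en-1-one | C=C(C)[C@H](O[Si](C)(C)C(C)(C)C)CC/C(C)=C/Cc1c(OC(C)=O)ccc(C(=O)/C=C/c2ccc(OC(C)=O)cc2)c1OC(C)=O | intermediate
14 | (2E)-1-{2,4-bis(acetyloxy)-3-[(2E,6R)-6-hydroxy-3,7-dimethylocta-2,7-dien-1-yl]phenyl}-3-[4-(acetyloxy)phenyl]prop-2-en-1-one | C=C(C)[C@H](O)CC/C(C)=C/Cc1c(OC(C)=O)ccc(C(=O)/C=C/c2ccc(OC(C)=O)cc2)c1OC(C)=O | intermediate
15 | (2E)-1-{2,4-dihydroxy-3-[(2E,6R)-6-hydroxy-3,7-dimethylocta-2,7-dien-1-yl]phenyl}-3-(4-hydroxyphenyl)prop-2-en-1-one | C=C(C)[C@H](O)CC/C(C)=C/Cc1c(O)ccc(C(=O)/C=C/c2ccc(O)cc2)c1O | target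

**Step count and risks**

Total steps: 9. Longest linear sequence: 6 steps (steps 4 to 9, from pent-4-ynoic acid 6); the chalcone arm contributes 3 steps before the union.

Steps most likely to fail:

1. Step 8. The alane (or residual Me3Al) may attack the enone or the aryl acetates faster than the palladium cycle turns over, or a methyl group may be transferred in place of the alkenyl group. Fallback, a polarity-reversed Negishi coupling that sets out from 11 and 5 and comes back at 13: 11 would be carboaluminated as in step 8 and alane 12 quenched with I2 (THF, −30 °C) to give tert-butyl{[(3R,6E)-7-iodo-2,6-dimethylhepta-1,6-dien-3-yl]oxy}dimethylsilane F1. Bromide 5 would be converted by LiCl-assisted zinc insertion (Zn dust, LiCl, THF, 0 °C → rt) into the benzylic zinc reagent {2,6-bis(acetyloxy)-3-[(2E)-3-(4-acetyloxyphenyl)prop-2-enoyl]benzyl}zinc bromide F2, which tolerates ketones and esters. Pd-catalysed coupling of F1 with F2 (Pd(OAc)2/SPhos, THF, rt) should then give 13.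

2. Step 3. Bromine may add to the enone C=C, or the methyl group may be brominated twice, so that the mono-bromide cannot be obtained cleanly. Fallback, bromination before the enone exists, setting out from 1 and coming back at 5: 1 would be acetylated (Ac2O, pyridine, DMAP) to 1-[2,4-bis(acetyloxy)-3-methylphenyl]ethan-1-one F3 and brominated under Wohl–Ziegler conditions to 1-[2,4-bis(acetyloxy)-3-(bromomethyl)phenyl]ethan-1-one F4. A BF3·OEt2-mediated Claisen–Schmidt condensation of F4 with commercial 4-formylphenyl acetate, conditions under which O-acyl groups survive, should then give 5.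

3. Step 6. Facial discrimination between the isopropenyl group and the primary chain may be too weak (low enantiomeric purity), or 1,4-reduction may compete. Fallback, resolution in place of asymmetric reduction, setting out from 9 and coming back at 10: Luche reduction (NaBH4, CeCl3·7H2O, MeOH, −78 → 0 °C) would give racemic 2-methylhept-1-en-6-yn-3-ol F5. Sharpless kinetic resolution (Ti(OiPr)4, L-(+)-diisopropyl tartrate, t-BuOOH 0.6 equiv, 4 Å sieves, CH2Cl2, −20 °C) should epoxidise the fast-reacting (S)-enantiomer to the erythro epoxy alcohol (1S)-1-[(2R)-2-methyloxiran-2-yl]pent-4-yn-1-ol F6 and leave (R)-alcohol 10; 2-substituted 1-alken-3-ols are among the best substrates for this resolution.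

**Further compounds**

F1 | step 8 | tert-butyl{[(3R,6E)-7-iodo-2,6-dimethylhepta-1,6-dien-3-yl]oxy}dimethylsilane | C=C(C)[C@H](O[Si](C)(C)C(C)(C)C)CC/C(C)=C/I
F2 | step 8 | {2,6-bis(acetyloxy)-3-[(2E)-3-(4-acetyloxyphenyl)prop-2-enoyl]benzyl}zinc bromide | Br[Zn]Cc1c(OC(C)=O)ccc(C(=O)/C=C/c2ccc(OC(C)=O)cc2)c1OC(C)=O
F3 | step 3 | 1-[2,4-bis(acetyloxy)-3-methylphenyl]ethan-1-one | CC(=O)c1ccc(OC(C)=O)c(C)c1OC(C)=O
F4 | step 3 | 1-[2,4-bis(acetyloxy)-3-(bromomethyl)phenyl]ethan-1-one | CC(=O)c1ccc(OC(C)=O)c(CBr)c1OC(C)=O
F5 | step 6 | rac-2-methylhept-1-en-6-yn-3-ol | C=C(C)C(O)CCC#C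
F6 | step 6 | (1S)-1-[(2R)-2-methyloxiran-2-yl]pent-4-yn-1-ol | C#CCC[C@H](O)[C@@]1(C)CO1
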